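## Compound numbers

The numbers below are fixed here and used throughout; the full list with SMILES follows the steps.

- Ring A line: **1** 2,3-dimethoxyphenol; **2** 2,3-dimethoxy-1,4-benzoquinone; **3** 5,6-dimethoxybenzene-1,2,4-triyl triacetate; **4** 1-(2,3,6-trihydroxy-4,5-dimethoxyphenyl)ethan-1-one; **5** its acetonide; **6** the 4-hydroxychromene-2-thione; **7** the 2-(methylsulfanyl)chromone.
- Alkyne line: **8** chloroacetaldehyde dimethyl acetal; **9** lithium methoxyacetylide; **10** tributyl(methoxyethynyl)stannane; **11** the 2-(methoxyethynyl)chromone.
- Ketene line: **12** 3-oxocyclobutanecarboxylic acid; **13** 3-bromocyclobutanone; **14** cyclobutenone.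
- Key step and end: **15**–**18** transient intermediates of the benzannulation; **19** the protected flavone; **20** the target.

## Analysis of the target

The target **20** is a flavone: a γ-pyranone (ring C) fused to ring A and carrying ring B at C2. It has no stereocentre, and the C2–C1' axis, although twisted by two ortho substituents, is not expected to be configurationally stable. Ring A is fully substituted: C5 and C6 carry free hydroxyls (C5–OH chelated to the C4 carbonyl), C7 and C8 carry methoxy groups, and C8a carries O1. Ring B has a hydroxyl at C2' and a methoxy group at C6', so C1' sits between two different oxygen substituents. The sensitive parts are the 5,6-catechol, which oxidises easily and binds metals, and the pyranone, which can open in strong base or hot strong acid and reclose through O5 or O2' (isomerisation of the Wessely–Moser type). The main difficulty is that six phenolic oxygens must end as three hydroxyls and three methyl ethers in fixed positions, which late selective methylation or demethylation cannot be trusted to deliver. A second difficulty is steric, since ring B is a 2,6-disubstituted aryl group. The strategy rests on the triad C2'(OH)–C1'(chromonyl)–C6'(OMe) of ring B: a 2-substituted resorcinol monomethyl ether is the pattern that a vinylketene and a 1-methoxyalkyne produce, so ring B can be grown on a finished chromone with its two oxygens already differentiated.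

## Retrosynthetic reasoning

**20 to 19.** The last operation only frees the 5,6-diol, so the target is traced back to its isopropylidene ketal **19**. A cyclic ketal is chosen because it can bridge only the single catechol of ring A. It should survive base, palladium/copper catalysis and heat, and it leaves under mild aqueous acid that does not touch aryl methyl ethers.

**19 to 11 and 14.** Ring B is cut at C1'–C2' and C5'–C6'. C2' to C5' come from cyclobutenone **14** and C1' and C6' from the triple bond of alkynyl ether **11**. Cutting here makes the C2' hydroxyl descend from the ketone of **14** and the C6' methyl ether from the ether oxygen of **11**, so ring B needs neither a protecting group nor a later differentiation of its two oxygens. It also avoids acylating with a di-ortho-substituted benzoyl unit. The forward reaction has to deliver the right regiochemistry in the ketene–alkyne cycloaddition, and the alkyne must remain nucleophilic enough although it is conjugated to the chromone.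

**11 to 7 and 10.** The C2–C1' bond is cut. Alkynyl ethers are best introduced as a metal alkoxyacetylide, and C2 of a chromone is an electrophilic carbon once it carries a sulfur leaving group. A neutral palladium/copper coupling of thioether **7** with stannane **10** avoids the base and acid that the alkynyl ether would not tolerate.

**10 to 8, and 14 to 12.** Stannane **10** comes from acetal **8** by double elimination to acetylide **9** and trapping with tin. Cyclobutenone **14** comes from bromide **13** by elimination, and **13** from acid **12** by decarboxylative bromination. Both are short, separate branches.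

**7 to 5.** Ring C is cut at O1–C2 and C2–C3. C2 is brought in as a one-carbon dithio unit that condenses with the methyl ketone and the free phenol of **5** to give thione **6**. S-Methylation then leaves the sulfur on C2 as the leaving group needed above.

**5 to 4.** The ketal is removed retrosynthetically to triol **4**. Only one pair of hydroxyls in **4** is adjacent, so the ketal distinguishes the future O5/O6 from the future O1 without further selectivity.

**4 to 1.** The C–acetyl bond of **4** is cut at the only free ring position of triacetate **3**. The two C–O bonds at the future C5 and C6 are traced to quinone **2**, whose symmetry makes the site of acetoxylation unambiguous. Quinone **2** is the para-oxidation product of phenol **1**, which already holds the two methoxy groups of C7 and C8.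

## Alternatives that were turned down

**Alternative 1:** Ring A would be built by ring expansion of a 4-hydroxycyclobutenone made from a squaric ester and a metallated dioxinone.
- Disconnection and key step: ring A is cut between the future C5 and C4a. Thermolysis opens the four-membered ring to a dienylketene, which closes by 6π-electrocyclisation onto the dioxinone double bond and gives the benzodioxinone A1.
- For: all four ring A oxygens arrive in one piece in a defined order, the thermolysis is neutral, and this type of ring expansion is well established. On precedent for the key step it is stronger than the chosen route.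
- Against: A1 carries hydroxyls at the future C5 and C8 and methoxy groups at C6 and C7, whereas **20** needs hydroxyls at C5/C6 and methoxy groups at C7/C8. That forces one O-methylation and one selective demethylation at O6 next to other methyl ethers, or a squaric ester with two different alkoxy groups and a new regiochemical problem. Ring B would still have to be attached as a hindered 2,6-dioxygenated aryl ketone with a protecting group on O2'.
- Comparison: it solves the easier half of the molecule, since the ring A oxygens are cheaply reached by quinone chemistry (steps 1 to 3). In place of the better precedent, the chosen route offers the correct oxygen pattern on both rings without any late editing of methyl ethers.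

**Alternative 2:** Ring A would be folded from an oxygenated keto-ester chain attached to a preformed 2-aryl-4-pyranone.
- Disconnection and key step: the C4a–C5 bond is cut. A vinylogous enolate of the pyranone attacks the terminal ester through C4a in a Claisen-type closure, and enolisation aromatises ring A to A2.
- For: it follows the biosynthetic logic, and O6 (benzyl) and O8 (methyl) are differentiated from the start. The chelated O5 should allow selective methylation of O7 before hydrogenolysis. On differentiating the ring A oxygens without oxidation chemistry it is as strong as the chosen route.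
- Against: the acyclic precursor, with two α-alkoxy groups between three carbonyls, is long to prepare and prone to enolisation and elimination. O-acylation or closure through the other enolate carbon can compete. Ring B with its protected phenol must already be in place, and three further steps follow the key step.
- Comparison: it is longer and its key step is at least as uncertain. The chosen route offers a short, classical approach to its precursor and puts its single uncertain step on a stable, purifiable substrate.

**Alternative 3:** Ring C would be closed by intramolecular acylation of a 3-aryloxy-3-arylacrylic acid.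
- Disconnection and key step: the C4–C4a bond is cut. The acid, made by adding a ring A phenol to an arylpropiolic ester, is activated as a mixed anhydride and acylates C4a to give A3.
- For: the ring A partner has a single free ring carbon, so the regiochemistry is unambiguous, and it needs no acetyl group. The reaction type is known on ordinary substrates, and A3 is simply the O-benzyl ether of **19**. On certainty of the key step this alternative is stronger than the chosen route.
- Against: a hindered phenol must add to a hindered, electron-rich arylpropiolate. Only the acrylic acid isomer with the carboxyl cis to the aryloxy group can cyclise. The acidic acylation conditions threaten the ketal, and ring B needs a separately made, protected alkyne and a final debenzylation.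
- Comparison: the step count is similar. In place of the higher certainty, the chosen route forms ring B with its hydroxyl free and its methyl ether in place, uses no protecting group on ring B and no acid while the ring is formed, and could give ring B analogues simply by changing the cyclobutenone.

Key step: step 11

Remark: ring positions follow flavone numbering (O1 to C4 in ring C, C5 to C8 in ring A, C1' to C6' in ring B). "5,6-Acetonide" means that O5 and O6 are bridged by a C(CH3)2 group. The target is achiral, so the only stereodescriptor needed is the double-bond geometry of the transient **17**.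

## Route

Step 1
Reactants: 1 2,3-dimethoxyphenol
Product: 2 2,3-dimethoxy-1,4-benzoquinone
Conditions: (KSO3)2NO (2.2 equiv), KH2PO4, H2O/acetone, 0 °C to rt
Reagents that add atoms: potassium nitrosodisulfonate, [K+].[K+].[O]N(S(=O)(=O)[O-])S(=O)(=O)[O-]
Why: Teuber oxidation: the nitrosodisulfonate radical oxidises a phenol with a free para position to the para-quinone, and in 1 that position (C4) is unsubstituted and activated by the neighbouring methoxy group.

Step 2
Reactants: 2 2,3-dimethoxy-1,4-benzoquinone
Product: 3 5,6-dimethoxybenzene-1,2,4-triyl triacetate
Conditions: Ac2O, H2SO4 (cat.), rt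
Reagents that add atoms: acetic anhydride, CC(=O)OC(C)=O
Why: Thiele–Winter acetoxylation: acid-catalysed conjugate addition to the unsubstituted C=C bond of the quinone, enolisation and O-acetylation of all three hydroxyls; C5 and C6 of 2 are equivalent by symmetry, so a single triacetate should form.

Step 3
Reactants: 3 5,6-dimethoxybenzene-1,2,4-triyl triacetate
Product: 4 1-(2,3,6-trihydroxy-4,5-dimethoxyphenyl)ethan-1-one
Conditions: BF3·OEt2 (3 equiv), AcOH, 90 °C, N2; then 1 M HCl aq., 60 °C
Reagents that add atoms: none
Why: Fries rearrangement: the Lewis acid transfers one O-acetyl group to C3 of 3, the only unsubstituted ring carbon, and the other two acetates are hydrolysed in the acidic work-up. The ketone ends up between two hydroxyls, so no methoxy group sits next to the carbonyl where chelation-assisted demethylation could occur.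

Step 4
Reactants: 4 1-(2,3,6-trihydroxy-4,5-dimethoxyphenyl)ethan-1-one
Product: 5 1-(5-hydroxy-6,7-dimethoxy-2,2-dimethyl-1,3-benzodioxol-4-yl)ethan-1-one
Conditions: Me2C(OMe)2, TsOH·H2O (cat.), PhMe, reflux with removal of MeOH (4 Å sieves), N2
Reagents that add atoms: 2,2-dimethoxypropane, COC(C)(C)OC
Why: Acid-catalysed transketalisation: only the hydroxyls at C2 and C3 of the aryl ring of 4 are adjacent, so the five-membered dioxole can form only there, and removal of methanol drives the equilibrium. The hydroxyl at C6, the future O1, stays free and chelated to the ketone.

Step 5
Reactants: 5 1-(5-hydroxy-6,7-dimethoxy-2,2-dimethyl-1,3-benzodioxol-4-yl)ethan-1-one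
Product: 6 4-hydroxy-7,8-dimethoxy-2H-chromene-2-thione 5,6-acetonide
Conditions: KOt-Bu (3.5 equiv), CS2 (1.5 equiv), THF, 0 °C to rt; cold 1 M HCl to pH 4
Reagents that add atoms: carbon disulfide, S=C=S
Why: Known annulation of 2-hydroxyacetophenones: the ketone enolate adds to CS2 and the phenoxide closes onto the dithiocarboxylate carbon with loss of hydrosulfide, which forms C2–C3 and O1–C2. Only one phenol is free in 5, so the ring can close in one direction only.

Step 6
Reactants: 6 4-hydroxy-7,8-dimethoxy-2H-chromene-2-thione 5,6-acetonide
Product: 7 7,8-dimethoxy-2-(methylsulfanyl)chromone 5,6-acetonide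
Conditions: MeI (1.1 equiv), K2CO3, acetone, rt
Reagents that add atoms: iodomethane, CI
Why: S-Alkylation of the ambident thione anion: the soft sulfur reacts with iodomethane in preference to O4 and gives the chromone as a vinylogous thioester.

Step 7
Reactants: 8 chloroacetaldehyde dimethyl acetal
Product: 10 tributyl(methoxyethynyl)stannane, via lithium methoxyacetylide 9 (not isolated)
Conditions: LiNEt2 (3.1 equiv, from Et2NH and n-BuLi), THF, 0 °C; then Bu3SnCl (1.0 equiv), −78 °C to rt; distillation
Reagents that add atoms: tributyltin chloride, CCCC[Sn](Cl)(CCCC)CCCC
Why: The amide base is used three times: elimination of methanol and of hydrogen chloride from 8 and deprotonation of the resulting alkyne give 9, which is stannylated at carbon. The route from α-chloroacetals to alkoxyethynyl metal reagents is established.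

Step 8
Reactants: 7 7,8-dimethoxy-2-(methylsulfanyl)chromone 5,6-acetonide; 10 tributyl(methoxyethynyl)stannane
Product: 11 7,8-dimethoxy-2-(methoxyethynyl)chromone 5,6-acetonide
Conditions: Pd(PPh3)4 (5 mol %), CuO2PPh2 (monovalent copper diphenylphosphinate, 1.5 equiv), THF, 50 °C; chromatography on base-washed silica
Reagents that add atoms: none
Why: Liebeskind–Srogl coupling in its organostannane form: the thiophilic monovalent copper salt activates the C2–S bond for oxidative addition to zerovalent palladium and takes up the thiolate, the alkynyl group is transferred from tin, and reductive elimination forms C2–C1'. The conditions are neutral and free of base and fluoride, as the acid-sensitive alkynyl ether and the ketal require.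

Step 9
Reactants: 12 3-oxocyclobutanecarboxylic acid
Product: 13 3-bromocyclobutan-1-one
Conditions: HgO, Br2, MgSO4, CH2Cl2, reflux
Reagents that add atoms: bromine, BrBr
Why: Hunsdiecker reaction in the Cristol–Firth modification: the mercury carboxylate gives an acyl hypobromite that loses CO2 in a radical chain and takes up bromine at C3; the ketone is inert to these conditions.

Step 10
Reactants: 13 3-bromocyclobutan-1-one
Product: 14 cyclobut-2-en-1-one
Conditions: n-Bu3N, neat, rt; vacuum transfer into a −78 °C trap
Reagents that add atoms: none
Why: Dehydrobromination of a β-bromo ketone by an E1cB pathway with a tertiary amine; the volatile enone is taken off under vacuum as it forms and used cold without delay, because it polymerises on standing.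

Step 11
Reactants: 11 7,8-dimethoxy-2-(methoxyethynyl)chromone 5,6-acetonide; 14 cyclobut-2-en-1-one
Product: 19 2-(2-hydroxy-6-methoxyphenyl)-7,8-dimethoxychromone 5,6-acetonide, via vinylketene 15 (not isolated), via cyclobutenone adduct 16 (not isolated), via dienylketene 17 (not isolated), via cyclohexadienone 18 (not isolated)
Conditions: 14 (2.5 equiv, in portions), PhMe, sealed tube, 80 °C then 110 °C; K2CO3, MeOH, rt in the work-up
Reagents that add atoms: none
Why: Proposed new method: the closest known reaction type is the Danheiser benzannulation of cyclobutenones with 1-alkoxyalkynes, siloxyalkynes and ynamides, extended here to an alkynyl ether conjugated to the acceptor carbon C2 of a chromone. At 80 °C 14 undergoes 4π-electrocyclic ring opening to vinylketene 15; in a [2+2] cycloaddition across the ketene C=C bond the ketene carbonyl carbon (future C2') is attacked by C1' of 11 and the ketene α-carbon (future C5') joins the methoxy-bearing C6', giving 16. Reversible 4π opening of 16 gives dienylketene 17, and the isomer with the vinyl group cis to the ketene carbon closes ring B by a thermal disrotatory 6π-electrocyclisation that joins C2' to C3'; enolisation of 18 then gives phenol 19. The six-membered carbocycle is thus closed by a pericyclic step, and no stereocentre survives, because the only sp3 centre of 16 becomes trigonal on ring opening. The step needs the regiochemistry of the [2+2] addition and chemoselectivity for the triple bond over the chromone C2=C3 bond. The methoxy donor and the chromone acceptor polarise the triple bond in the same sense (C6' positive, C1' negative), so the chromone should lower the rate but not reverse the direction of addition, and the electron-poor C2=C3 bond is no ketenophile. A methyl ether cannot lose an alkene by a retro-ene reaction on heating, the neutral conditions spare the ketal and the pyranone, and O-acylation of the new phenol by surplus ketene is reversed by the carbonate–methanol work-up.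

Step 12
Reactants: 19 2-(2-hydroxy-6-methoxyphenyl)-7,8-dimethoxychromone 5,6-acetonide
Product: 20 5,6,2'-trihydroxy-7,8,6'-trimethoxyflavone
Conditions: TFA/H2O (9:1), rt, N2
Reagents that add atoms: none
Why: Acid-catalysed hydrolysis of the cyclic ketal; aryl methyl ethers are stable to aqueous trifluoroacetic acid, and at room temperature the pyranone should not open, so isomerisation through O5 or O2' is not expected.

## Compound list

1 | 2,3-dimethoxyphenol | COc1cccc(O)c1OC | starting material
2 | 2,3-dimethoxy-1,4-benzoquinone | COC1=C(OC)C(=O)C=CC1=O | intermediate
3 | 5,6-dimethoxybenzene-1,2,4-triyl triacetate | COc1c(OC)c(OC(C)=O)c(OC(C)=O)cc1OC(C)=O | intermediate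
4 | 1-(2,3,6-trihydroxy-4,5-dimethoxyphenyl)ethan-1-one | CC(=O)c1c(O)c(OC)c(OC)c(O)c1O | intermediate
5 | 1-(5-hydroxy-6,7-dimethoxy-2,2-dimethyl-1,3-benzodioxol-4-yl)ethan-1-one | CC(=O)c1c(O)c(OC)c(OC)c2OC(C)(C)Oc12 | intermediate
6 | 4-hydroxy-7,8-dimethoxy-2H-chromene-2-thione 5,6-acetonide | S=c1cc(O)c2c3OC(C)(C)Oc3c(OC)c(OC)c2o1 | intermediate
7 | 7,8-dimethoxy-2-(methylsulfanyl)chromone 5,6-acetonide | CSc1cc(=O)c2c3OC(C)(C)Oc3c(OC)c(OC)c2o1 | intermediate
8 | chloroacetaldehyde dimethyl acetal | COC(CCl)OC | starting material
9 | lithium methoxyacetylide | [Li+].[C-]#COC | intermediate
10 | tributyl(methoxyethynyl)stannane | CCCC[Sn](CCCC)(CCCC)C#COC | intermediate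
11 | 7,8-dimethoxy-2-(methoxyethynyl)chromone 5,6-acetonide | COC#Cc1cc(=O)c2c3OC(C)(C)Oc3c(OC)c(OC)c2o1 | intermediate
12 | 3-oxocyclobutanecarboxylic acid | O=C1CC(C(=O)O)C1 | starting material
13 | 3-bromocyclobutan-1-one | O=C1CC(Br)C1 | intermediate
14 | cyclobut-2-en-1-one | O=C1C=CC1 | intermediate
15 | buta-1,3-dien-1-one (vinylketene) | C=CC=C=O | intermediate
16 | 3-methoxy-4-vinylcyclobut-2-en-1-one carrying the chromon-2-yl group of 11 at C2 (racemic) | C=CC1C(=O)C(c2cc(=O)c3c4OC(C)(C)Oc4c(OC)c(OC)c3o2)=C1OC | intermediate
17 | (3E)-3-methoxyhexa-1,3,5-trien-1-one carrying the chromon-2-yl group of 11 at C2 | C=C/C=C(/OC)C(=C=O)c1cc(=O)c2c3OC(C)(C)Oc3c(OC)c(OC)c2o1 | intermediate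
18 | 3-methoxycyclohexa-2,4-dien-1-one carrying the chromon-2-yl group of 11 at C2 | COC1=C(c2cc(=O)c3c4OC(C)(C)Oc4c(OC)c(OC)c3o2)C(=O)CC=C1 | intermediate
19 | 2-(2-hydroxy-6-methoxyphenyl)-7,8-dimethoxychromone 5,6-acetonide | COc1cccc(O)c1-c1cc(=O)c2c3OC(C)(C)Oc3c(OC)c(OC)c2o1 | intermediate
20 | 5,6,2'-trihydroxy-7,8,6'-trimethoxyflavone | COc1cccc(O)c1-c1cc(=O)c2c(O)c(O)c(OC)c(OC)c2o1 | target

## Step count and least certain steps

Total step count: 12. Longest linear sequence: 9 steps (steps 1, 2, 3, 4, 5, 6, 8, 11 and 12).

**Step 11 (key step, proposed new method).** The chromone spreads the electron density of C1' onto C3 and the carbonyl oxygen. The [2+2] addition may therefore become so slow that self-condensation and polymerisation of 14 and 15 consume the ketene first, or acylation may begin at C3 of the chromone. The fallback uses known chemistry, sets out from 5 and comes back at 19: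
- The phenol of 5 is acylated (pyridine, CH2Cl2) with 2-(allyloxy)-6-methoxybenzoyl chloride F1, made from the corresponding acid with oxalyl chloride. This gives 4-acetyl-6,7-dimethoxy-2,2-dimethyl-1,3-benzodioxol-5-yl 2-(allyloxy)-6-methoxybenzoate F2.
- Baker–Venkataraman rearrangement with LiN(SiMe3)2 in THF moves the aroyl group to carbon and gives 1-(5-hydroxy-6,7-dimethoxy-2,2-dimethyl-1,3-benzodioxol-4-yl)-3-[2-(allyloxy)-6-methoxyphenyl]propane-1,3-dione F3.
- Cyclodehydration with catalytic TsOH in refluxing toluene, with water removed so that the ketal stays, gives 2-[2-(allyloxy)-6-methoxyphenyl]-7,8-dimethoxychromone 5,6-acetonide F4.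
- Deallylation with Pd(PPh3)4 and morpholine in THF returns 19.

**Step 8.** The coupling may fail through slow oxidative addition at the electron-rich vinylogous thioester. The alkynyl ether may also be lost by protodestannylation, or by addition of thiolate or phosphinate to the electrophilic C6' of the product. The fallback sets out from 7 and comes back at 11. Oxidation with mCPBA gives 7,8-dimethoxy-2-(methylsulfonyl)chromone 5,6-acetonide F5. F5 is treated at −78 °C with 9, generated as in step 7 and transmetalated to zinc if the lithium reagent attacks C4. Addition at C2 and loss of methanesulfinate then give 11 without any transition metal catalyst.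

**Step 4.** Ketalisation may stay incomplete, because one of the two hydroxyls is held in a hydrogen bond to the ketone and the ring is electron-poor. The para-dihydroxy arrangement may also be oxidised by air during the long heating. The fallback places the ketal before the ketone; it sets out from 3 and comes back at 5:
- Methanolysis (K2CO3, degassed MeOH) gives 5,6-dimethoxybenzene-1,2,4-triol F6.
- F6 is ketalised at once with 2,2-dimethoxypropane and TsOH to 6,7-dimethoxy-2,2-dimethyl-1,3-benzodioxol-5-ol F7.
- MOMCl and i-Pr2NEt give 6,7-dimethoxy-5-(methoxymethoxy)-2,2-dimethyl-1,3-benzodioxole F8.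
- Directed ortho-lithiation (n-BuLi, TMEDA, THF) at the only ring hydrogen, between two oxygen substituents, and quenching with N-methoxy-N-methylacetamide give 1-[6,7-dimethoxy-5-(methoxymethoxy)-2,2-dimethyl-1,3-benzodioxol-4-yl]ethan-1-one F9.
- Brief treatment with dilute HCl in THF removes the acetal ortho to the ketone and returns 5.

**Step 5.** Ring closure of the hindered phenoxide onto the dithiocarboxylate may be incomplete, and the acidification may start to hydrolyse the ketal. The fallback sets out from 5 and comes back at 7, bypassing 6. NaH and CS2 followed by two equivalents of MeI give 1-(5-hydroxy-6,7-dimethoxy-2,2-dimethyl-1,3-benzodioxol-4-yl)-3,3-bis(methylsulfanyl)prop-2-en-1-one F10. On warming in THF, the phenoxide of F10 adds to the ketene dithioacetal carbon and expels methanethiolate to give 7 under basic conditions throughout.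

## Further compounds

F1 | step 11 | 2-(allyloxy)-6-methoxybenzoyl chloride | C=CCOc1cccc(OC)c1C(Cl)=O
F2 | step 11 | 4-acetyl-6,7-dimethoxy-2,2-dimethyl-1,3-benzodioxol-5-yl 2-(allyloxy)-6-methoxybenzoate | CC(=O)c1c(OC(=O)c2c(OC)cccc2OCC=C)c(OC)c(OC)c2OC(C)(C)Oc12
F3 | step 11 | 1-(5-hydroxy-6,7-dimethoxy-2,2-dimethyl-1,3-benzodioxol-4-yl)-3-[2-(allyloxy)-6-methoxyphenyl]propane-1,3-dione | C=CCOc1cccc(OC)c1C(=O)CC(=O)c1c(O)c(OC)c(OC)c2OC(C)(C)Oc12
F4 | step 11 | 2-[2-(allyloxy)-6-methoxyphenyl]-7,8-dimethoxychromone 5,6-acetonide | C=CCOc1cccc(OC)c1-c1cc(=O)c2c3OC(C)(C)Oc3c(OC)c(OC)c2o1
F5 | step 8 | 7,8-dimethoxy-2-(methylsulfonyl)chromone 5,6-acetonide | CS(=O)(=O)c1cc(=O)c2c3OC(C)(C)Oc3c(OC)c(OC)c2o1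
F6 | step 4 | 5,6-dimethoxybenzene-1,2,4-triol | COc1c(O)cc(O)c(O)c1OC
F7 | step 4 | 6,7-dimethoxy-2,2-dimethyl-1,3-benzodioxol-5-ol | COc1c(O)cc2OC(C)(C)Oc2c1OC
F8 | step 4 | 6,7-dimethoxy-5-(methoxymethoxy)-2,2-dimethyl-1,3-benzodioxole | COCOc1cc2OC(C)(C)Oc2c(OC)c1OC
F9 | step 4 | 1-[6,7-dimethoxy-5-(methoxymethoxy)-2,2-dimethyl-1,3-benzodioxol-4-yl]ethan-1-one | COCOc1c(OC)c(OC)c2OC(C)(C)Oc2c1C(C)=O
F10 | step 5 | 1-(5-hydroxy-6,7-dimethoxy-2,2-dimethyl-1,3-benzodioxol-4-yl)-3,3-bis(methylsulfanyl)prop-2-en-1-one | CSC(SC)=CC(=O)c1c(O)c(OC)c(OC)c2OC(C)(C)Oc12
A1 | alternative 1 | 5,8-dihydroxy-6,7-dimethoxy-2,2-dimethyl-4H-1,3-benzodioxin-4-one | CC1(C)OC(=O)c2c(O)c(OC)c(OC)c(O)c2O1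
A2 | alternative 2 | 6-(benzyloxy)-2-(2-benzyloxy-6-methoxyphenyl)-5,7-dihydroxy-8-methoxychromen-4-one | COc1cccc(OCc2ccccc2)c1-c1cc(=O)c2c(O)c(OCc3ccccc3)c(O)c(OC)c2o1
A3 | alternative 3 | 2-(2-benzyloxy-6-methoxyphenyl)-7,8-dimethoxychromone 5,6-acetonide | COc1cccc(OCc2ccccc2)c1-c1cc(=O)c2c3OC(C)(C)Oc3c(OC)c(OC)c2o1
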